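**Plan**

- The target is a 3',6-linked biflavone: C3' of ring B of unit 1 (5-hydroxy-7,4'-dimethoxyflavone) is bonded to C6 of unit 2 (acacetin).
- Retrosynthesis: after removal of three methoxymethyl ethers and the 4'-O-methyl group, ring B of unit 1 is cut at C1'–C2' and C1'–C6'. Its C4' oxygen is para to C1', C1' sits on chromone C2 and C3' carries unit 2, so C2'–C6' are the five carbons of a 3-aryl-4-pyranone and C1' is the acidic methyl carbon of a 2-methylchromone.
- The pyranone is cut back through a bis-enaminone to an aryl acetone, this to a 6-allyl group, and that to the 5-O-allyl ether of acacetin (Claisen shift). The methylchromone is cut to 2',6'-dihydroxy-4'-methoxyacetophenone and ethyl acetate.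
- Forward: acacetin receives the pyranone ring at C6 (steps 1–6), the chromone ring of unit 1 is closed separately (steps 7–8), ring B is formed last from the two halves (step 9), and O-methylation and acetal removal finish the synthesis (steps 10–11).
- Stereochemistry: the target has no stereocentre, so nothing has to be controlled.

Key step: step 9

Remark: the biaryl bond C3'–C6 carries only three small ortho substituents and no configuration is specified for it, so it is treated as freely rotating and the target as achiral. Primed locants refer to ring B of the flavone named.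

**Route**

Step 1
Reactants: 1 acacetin (5,7-dihydroxy-4'-methoxyflavone)
Product: 2 5-hydroxy-4'-methoxy-7-(methoxymethoxy)flavone
Conditions: MOMCl (1.1 equiv), K2CO3, acetone, rt
Reagents that add atoms: chloromethyl methyl ether, COCCl
Why: The 7-hydroxyl is the only non-chelated phenol, the 5-hydroxyl being hydrogen-bonded to the C4 carbonyl, so a Williamson-type O-alkylation with one equivalent of reagent should stop at the 7-ether.

Step 2
Reactants: 2 5-hydroxy-4'-methoxy-7-(methoxymethoxy)flavone; 3 allyl bromide
Product: 4 5-(allyloxy)-4'-methoxy-7-(methoxymethoxy)flavone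
Conditions: K2CO3, DMF, 60 °C
Reagents that add atoms: allyl bromide (3), C=CCBr
Why: With the 7-position capped, the chelated 5-phenol can be driven to react in a Williamson etherification with an unhindered allylic bromide in warm DMF.

Step 3
Reactants: 4 5-(allyloxy)-4'-methoxy-7-(methoxymethoxy)flavone
Product: 5 6-allyl-5-hydroxy-4'-methoxy-7-(methoxymethoxy)flavone
Conditions: PhNEt2, 200 °C (sealed tube)
Reagents that add atoms: none
Why: The aromatic Claisen rearrangement ([3,3]-sigmatropic shift) can deliver the allyl group only to C6, the one free ortho position (the other ortho carbon is the ring-fusion carbon C4a), and tautomerisation restores the chelated 5-phenol.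

Step 4
Reactants: 5 6-allyl-5-hydroxy-4'-methoxy-7-(methoxymethoxy)flavone
Product: 6 6-allyl-4'-methoxy-5,7-bis(methoxymethoxy)flavone
Conditions: NaH, DMF, 0 °C; MOMCl, 0 °C to rt
Reagents that add atoms: chloromethyl methyl ether, COCCl
Why: NaH breaks the chelate and the phenoxide is alkylated (Williamson-type acetal ether formation); the cap is needed because a free ortho-hydroxyl would cyclise onto the alkene in the palladium step and later onto the pyranone.

Step 5
Reactants: 6 6-allyl-4'-methoxy-5,7-bis(methoxymethoxy)flavone
Product: 7 4'-methoxy-5,7-bis(methoxymethoxy)-6-(2-oxopropyl)flavone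
Conditions: PdCl2 (10 mol %), CuCl (co-catalyst), O2 (1 atm), DMF–H2O (7:1), rt
Reagents that add atoms: water, O (it supplies the carbonyl oxygen; dioxygen, O=O, is the terminal oxidant)
Why: Wacker–Tsuji oxidation of the terminal alkene (Markovnikov hydroxypalladation, then β-hydride elimination) should give the methyl ketone, as is usual for allylarenes, and the acetal ethers and the electron-poor flavone double bond should not interfere.

Step 6
Reactants: 7 4'-methoxy-5,7-bis(methoxymethoxy)-6-(2-oxopropyl)flavone; 8 N,N-dimethylformamide dimethyl acetal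
Product: 10 4'-methoxy-5,7-bis(methoxymethoxy)-6-(4-oxo-4H-pyran-3-yl)flavone, via bis-enaminone 9 (not isolated)
Conditions: 8 (neat, excess), 110 °C; evaporation; AcOH–THF–H2O, 50 °C
Reagents that add atoms: N,N-dimethylformamide dimethyl acetal (8), COC(OC)N(C)C; water, O
Why: Both α-positions of the aryl acetone condense with the amide acetal (aminomethylenation), and aqueous acetic acid hydrolyses one enamine to the enol, which displaces the second dimethylamino group by 6-endo addition–elimination to close the 4-pyranone, an established pyranone synthesis from methylene ketones; acetic acid is too weak to cleave the methoxymethyl ethers.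

Step 7
Reactants: 11 2',6'-dihydroxy-4'-methoxyacetophenone; 12 ethyl acetate
Product: 14 5-hydroxy-7-methoxy-2-methylchromone (eugenin), via diketone 13 (not isolated)
Conditions: NaH (5 equiv), EtOAc, THF, reflux; then conc. HCl, MeOH, reflux
Reagents that add atoms: ethyl acetate (12), CCOC(C)=O
Why: Claisen condensation of the ketone enolate (phenols held as phenoxides) with ethyl acetate gives the 1,3-diketone, which undergoes acid-catalysed cyclodehydration onto an ortho-hydroxyl; the two hydroxyls are equivalent, so a single 2-methylchromone should result.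

Step 8
Reactants: 14 5-hydroxy-7-methoxy-2-methylchromone
Product: 15 7-methoxy-5-(methoxymethoxy)-2-methylchromone
Conditions: NaH, DMF, 0 °C; MOMCl, 0 °C to rt
Reagents that add atoms: chloromethyl methyl ether, COCCl
Why: Williamson-type alkylation of the sodium phenoxide; masking the 5-hydroxyl keeps the chromone from becoming a phenoxide in the next step, which would lower the acidity of the 2-methyl group.

Step 9
Reactants: 10 4'-methoxy-5,7-bis(methoxymethoxy)-6-(4-oxo-4H-pyran-3-yl)flavone; 15 7-methoxy-5-(methoxymethoxy)-2-methylchromone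
Product: 17 4'-hydroxy-7-methoxy-5-(methoxymethoxy)-3'-[2-(4-methoxyphenyl)-5,7-bis(methoxymethoxy)-4-oxo-4H-chromen-6-yl]flavone, via ring-opened enolate 16 (not isolated)
Conditions: 10 and 15 (1.5 equiv) in THF–t-BuOH, t-BuOK (3 equiv) added slowly at 0 °C, then 60 °C; AcOH quench
Reagents that add atoms: none
Why: Proposed new method: tert-butoxide reversibly deprotonates the 2-methyl group of 15 to a vinylogous enolate, which adds in conjugate fashion to an unsubstituted terminus (C6 or C2) of the 4-pyranone of 10; the adduct expels the ring oxygen as the enolate of a β-keto aldehyde (retro-oxa-Michael opening) to give 16, whose chromonyl methylene, now doubly activated, is deprotonated again and condenses with the formyl carbon, and loss of water and tautomerisation give the 4'-phenoxide. The closest known reactions are the conversion of pyrylium salts into benzenes by nitromethane and other one-carbon CH-acids and the related base-mediated ring transformations of activated 4-pyranones and chromones; a weakly acidic 2-methylchromone has not served as the one-carbon partner, although its alkoxide-mediated condensation with aldehydes shows that the carbanion is accessible. Ring B is closed by a 6-exo-trig intramolecular aldol condensation (the enolate double bond lying inside the new ring), the other bond to C1' having been made in the intermolecular conjugate addition, and no stereocentre is created. The step needs 1,4- rather than 1,2-addition to the pyranone, no attack on the flavone of 10 and no self-condensation of 15, which the two unhindered, unsubstituted pyranone termini (every chromone and flavone C2 is substituted and deactivated by 5,7-oxygenation), the reversibility of carbonyl addition and the slow addition of base in the presence of the pyranone are meant to secure. Both termini lead to the same 3'-aryl-4'-hydroxyphenyl ring, the two acetal ethers flanking C6 keep a phenoxide from attacking the pyranone, and tert-butanol acts as the proton shuttle that lets the enolate-masked aldehyde react, with aromatisation as the driving force.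

Step 10
Reactants: 17 4'-hydroxy-7-methoxy-5-(methoxymethoxy)-3'-[2-(4-methoxyphenyl)-5,7-bis(methoxymethoxy)-4-oxo-4H-chromen-6-yl]flavone
Product: 18 7,4'-dimethoxy-5-(methoxymethoxy)-3'-[2-(4-methoxyphenyl)-5,7-bis(methoxymethoxy)-4-oxo-4H-chromen-6-yl]flavone
Conditions: MeI, K2CO3, DMF, rt
Reagents that add atoms: iodomethane, CI
Why: Williamson methylation of the only free phenol installs the 4'-methoxy group, all other hydroxyls being masked.

Step 11
Reactants: 18 7,4'-dimethoxy-5-(methoxymethoxy)-3'-[2-(4-methoxyphenyl)-5,7-bis(methoxymethoxy)-4-oxo-4H-chromen-6-yl]flavone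
Product: 19 5-hydroxy-7,4'-dimethoxy-3'-[5,7-dihydroxy-2-(4-methoxyphenyl)-4-oxo-4H-chromen-6-yl]flavone (CNP0281098.0)
Conditions: conc. HCl (cat.), MeOH–THF, 50 °C
Reagents that add atoms: none
Why: Acid-catalysed acetal exchange with methanol should remove all three methoxymethyl ethers while the aryl methyl ethers stay, under conditions mild enough to avoid Wessely–Moser isomerisation of the 6-aryl-5,7-dihydroxyflavone.

**Compound list**

1 | acacetin (5,7-dihydroxy-4'-methoxyflavone) | COc1ccc(-c2cc(=O)c3c(O)cc(O)cc3o2)cc1 | starting material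
2 | 5-hydroxy-4'-methoxy-7-(methoxymethoxy)flavone | COc1ccc(-c2cc(=O)c3c(O)cc(OCOC)cc3o2)cc1 | intermediate
3 | allyl bromide | C=CCBr | starting material
4 | 5-(allyloxy)-4'-methoxy-7-(methoxymethoxy)flavone | COc1ccc(-c2cc(=O)c3c(OCC=C)cc(OCOC)cc3o2)cc1 | intermediate
5 | 6-allyl-5-hydroxy-4'-methoxy-7-(methoxymethoxy)flavone | COc1ccc(-c2cc(=O)c3c(O)c(CC=C)c(OCOC)cc3o2)cc1 | intermediate
6 | 6-allyl-4'-methoxy-5,7-bis(methoxymethoxy)flavone | COc1ccc(-c2cc(=O)c3c(OCOC)c(CC=C)c(OCOC)cc3o2)cc1 | intermediate
7 | 4'-methoxy-5,7-bis(methoxymethoxy)-6-(2-oxopropyl)flavone | COc1ccc(-c2cc(=O)c3c(OCOC)c(CC(C)=O)c(OCOC)cc3o2)cc1 | intermediate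
8 | N,N-dimethylformamide dimethyl acetal | COC(OC)N(C)C | starting material
9 | 6-[(1E,4E)-1,5-bis(dimethylamino)-3-oxopenta-1,4-dien-2-yl]-4'-methoxy-5,7-bis(methoxymethoxy)flavone (drawn as the expected E,E isomer; the geometry is lost on ring closure) | COc1ccc(-c2cc(=O)c3c(OCOC)c(\C(=C/N(C)C)C(=O)/C=C/N(C)C)c(OCOC)cc3o2)cc1 | intermediate (not isolated)
10 | 4'-methoxy-5,7-bis(methoxymethoxy)-6-(4-oxo-4H-pyran-3-yl)flavone | COc1ccc(-c2cc(=O)c3c(OCOC)c(-c4coccc4=O)c(OCOC)cc3o2)cc1 | intermediate
11 | 2',6'-dihydroxy-4'-methoxyacetophenone | CC(=O)c1c(O)cc(OC)cc1O | starting material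
12 | ethyl acetate | CCOC(C)=O | starting material
13 | 1-(2,6-dihydroxy-4-methoxyphenyl)butane-1,3-dione | CC(=O)CC(=O)c1c(O)cc(OC)cc1O | intermediate (not isolated)
14 | 5-hydroxy-7-methoxy-2-methylchromone (eugenin) | Cc1cc(=O)c2c(O)cc(OC)cc2o1 | intermediate
15 | 7-methoxy-5-(methoxymethoxy)-2-methylchromone | Cc1cc(=O)c2c(OCOC)cc(OC)cc2o1 | intermediate
16 | 6-{(1Z,4Z)-1-hydroxy-6-[7-methoxy-5-(methoxymethoxy)-4-oxo-4H-chromen-2-yl]-3-oxohexa-1,4-dien-2-yl}-4'-methoxy-5,7-bis(methoxymethoxy)flavone, present in the flask as its potassium enolate (drawn as the 4Z isomer that can close; the 4E isomer should equilibrate through the dienolate) | COc1ccc(-c2cc(=O)c3c(OCOC)c(/C(=C/O)C(=O)/C=C\Cc4cc(=O)c5c(OCOC)cc(OC)cc5o4)c(OCOC)cc3o2)cc1 | intermediate (not isolated)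
17 | 4'-hydroxy-7-methoxy-5-(methoxymethoxy)-3'-[2-(4-methoxyphenyl)-5,7-bis(methoxymethoxy)-4-oxo-4H-chromen-6-yl]flavone | Oc1ccc(-c2cc(=O)c3c(OCOC)cc(OC)cc3o2)cc1-c1c(OCOC)cc2oc(-c3ccc(OC)cc3)cc(=O)c2c1OCOC | intermediate
18 | 7,4'-dimethoxy-5-(methoxymethoxy)-3'-[2-(4-methoxyphenyl)-5,7-bis(methoxymethoxy)-4-oxo-4H-chromen-6-yl]flavone | COc1ccc(-c2cc(=O)c3c(OCOC)cc(OC)cc3o2)cc1-c1c(OCOC)cc2oc(-c3ccc(OC)cc3)cc(=O)c2c1OCOC | intermediate
19 | 5-hydroxy-7,4'-dimethoxy-3'-[5,7-dihydroxy-2-(4-methoxyphenyl)-4-oxo-4H-chromen-6-yl]flavone (CNP0281098.0) | COc1ccc(-c2cc(=O)c3c(O)c(-c4cc(-c5cc(=O)c6c(O)cc(OC)cc6o5)ccc4OC)c(O)cc3o2)cc1 | target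

**Step count**

Total: 11 steps. Longest linear sequence: 9 steps (steps 1–6, 9, 10, 11 from acacetin); steps 7–8 form the second branch.

**Steps most likely to fail**

1. Step 9 (proposed new method). The sequence may stop after conjugate addition and ring opening, because the formyl group is held as a stabilised enolate and the aldol closure does not follow. The chromone anion may also self-condense, or the base may open the chromone rings. Fallback with known chemistry, giving up ring synthesis of ring B and making the biaryl bond by cross-coupling; it sets out from 2 and 11 and returns at 18. From 2, iodination ortho to the free chelated 5-hydroxyl (benzyltrimethylammonium dichloroiodate, CaCO3, CH2Cl2–MeOH) should give 5-hydroxy-6-iodo-4'-methoxy-7-(methoxymethoxy)flavone F1, and NaH/MOMCl in DMF its ether 6-iodo-4'-methoxy-5,7-bis(methoxymethoxy)flavone F2. From 11, Claisen–Schmidt condensation with 3-bromo-4-methoxybenzaldehyde (KOH, EtOH) should give the chalcone (E)-3-(3-bromo-4-methoxyphenyl)-1-(2,6-dihydroxy-4-methoxyphenyl)prop-2-en-1-one F3. Oxidative cyclisation (I2 cat., DMSO, 130 °C) should then give 3'-bromo-5-hydroxy-7,4'-dimethoxyflavone F4, and NaH/MOMCl its ether 3'-bromo-7,4'-dimethoxy-5-(methoxymethoxy)flavone F5. Miyaura borylation (B2pin2, Pd(dppf)Cl2, KOAc, dioxane, 90 °C) should give 7,4'-dimethoxy-5-(methoxymethoxy)-3'-(4,4,5,5-tetramethyl-1,3,2-dioxaborolan-2-yl)flavone F6. Suzuki–Miyaura coupling of F2 with F6 (Pd(OAc)2, SPhos, K3PO4, toluene–H2O, 90 °C) should give 18, and step 11 then completes the synthesis.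

2. Step 6. The second aminomethylenation at the hindered benzylic methylene may remain incomplete, or the labile 5-acetal may be lost during the acid closure, after which the freed phenol would attack the pyranone. Fallback that attaches a preformed pyranone by cross-coupling; it sets out from 2 and returns at 10. Compound 2 is converted as above into 5-hydroxy-6-iodo-4'-methoxy-7-(methoxymethoxy)flavone F1 and 6-iodo-4'-methoxy-5,7-bis(methoxymethoxy)flavone F2 (the same compounds as in the fallback for step 9). Miyaura borylation of F2 (B2pin2, Pd(dppf)Cl2, KOAc, dioxane, 90 °C) should give 4'-methoxy-5,7-bis(methoxymethoxy)-6-(4,4,5,5-tetramethyl-1,3,2-dioxaborolan-2-yl)flavone F7. Suzuki–Miyaura coupling of F7 with 3-bromo-4H-pyran-4-one (Pd(OAc)2, SPhos, anhydrous K3PO4, dioxane, 90 °C, to limit protodeboronation) should give 10, so that steps 2–6 are bypassed.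

3. Step 5. Under PdCl2 the allyl group may isomerise into conjugation with the arene before it is oxidised, or the acid formed may remove an acetal. Fallback that separates hydration from oxidation; it sets out from 6 and returns at 7. Mukaiyama hydration of the terminal alkene (Co(acac)2 cat., PhSiH3, O2, i-PrOH–THF, rt) should give racemic 6-(2-hydroxypropyl)-4'-methoxy-5,7-bis(methoxymethoxy)flavone F8 with Markovnikov selectivity through a radical pathway that cannot isomerise the alkene. Oxidation with Dess–Martin periodinane (CH2Cl2, NaHCO3, rt) should give 7; any ketone formed directly in the hydration converges on the same product.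

**Further compounds**

F1 | step 9 | 5-hydroxy-6-iodo-4'-methoxy-7-(methoxymethoxy)flavone | COc1ccc(-c2cc(=O)c3c(O)c(I)c(OCOC)cc3o2)cc1
F2 | step 9 | 6-iodo-4'-methoxy-5,7-bis(methoxymethoxy)flavone | COc1ccc(-c2cc(=O)c3c(OCOC)c(I)c(OCOC)cc3o2)cc1
F3 | step 9 | (E)-3-(3-bromo-4-methoxyphenyl)-1-(2,6-dihydroxy-4-methoxyphenyl)prop-2-en-1-one | COc1cc(O)c(C(=O)/C=C/c2ccc(OC)c(Br)c2)c(O)c1
F4 | step 9 | 3'-bromo-5-hydroxy-7,4'-dimethoxyflavone | COc1cc(O)c2c(c1)oc(-c1ccc(OC)c(Br)c1)cc2=O
F5 | step 9 | 3'-bromo-7,4'-dimethoxy-5-(methoxymethoxy)flavone | COCOc1cc(OC)cc2oc(-c3ccc(OC)c(Br)c3)cc(=O)c12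
F6 | step 9 | 7,4'-dimethoxy-5-(methoxymethoxy)-3'-(4,4,5,5-tetramethyl-1,3,2-dioxaborolan-2-yl)flavone | COCOc1cc(OC)cc2oc(-c3ccc(OC)c(B4OC(C)(C)C(C)(C)O4)c3)cc(=O)c12
F7 | step 6 | 4'-methoxy-5,7-bis(methoxymethoxy)-6-(4,4,5,5-tetramethyl-1,3,2-dioxaborolan-2-yl)flavone | COc1ccc(-c2cc(=O)c3c(OCOC)c(B4OC(C)(C)C(C)(C)O4)c(OCOC)cc3o2)cc1
F8 | step 5 | 6-(2-hydroxypropyl)-4'-methoxy-5,7-bis(methoxymethoxy)flavone (racemic) | COc1ccc(-c2cc(=O)c3c(OCOC)c(CC(C)O)c(OCOC)cc3o2)cc1
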